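**Retrosynthetic overview**

1. Target 19 comes from 18 by hydrogenolysis of four benzyl ethers; 18 comes from the protected 2,4-cis-flavan 16 by converting the ring B aryl triflate into the phenol through a boronate.
2. Key disconnection: delete O1 from the pyran ring of 16, which leads back to the 1,3-diarylindan-1-yl hydroperoxide 13. Forward, a Hock 1,2-aryl shift inserts O between C8a and C2 (five- to six-membered ring) and the oxocarbenium ion is reduced trans to the C4 aryl group.
3. Enabling feature: in the pyran ring, O1 lies between the aromatic carbon C8a of ring A and C2, a benzylic CH that carries ring B and sits 1,3 to the C4 stereocentre. Without O1, C2 is a tertiary, doubly benzylic carbon that can hold a peroxide; with O1 it is an aryl-stabilised oxocarbenium carbon.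
4. 13 comes from a ring B Grignard reagent and indanone 9; 9 from C-acylation of (R)-indanone 7; 7 from an asymmetric reductive Heck cyclisation of chalcone triflate 6; 6 from aldol condensation of 2 and 4.
5. Ring order: the three benzene rings are bought; the five-membered carbocycle is closed first (step 5, sets C4); the pyran ring is made last from it by ring enlargement (step 9, sets C2; both carbinol epimers converge).

Key step: step 9

Assumption: the (R)-bisphosphine in step 5 is taken to give the 3R indanone by analogy with related 2'-sulfonyloxychalcones; should the sense of induction be opposite, the (S)-ligand is used.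

**Step 1**
Reactants: 1 2,4,6-trihydroxybenzaldehyde
Product: 2 2,4,6-tris(benzyloxy)benzaldehyde
Conditions: BnBr (3.6 equiv), K2CO3, DMF, 60 °C
Reagents that add atoms: benzyl bromide, BrCc1ccccc1
Why: Williamson ether synthesis (SN2 O-alkylation of the three phenoxides); the formyl group tempers the ring, so O-benzylation should prevail over C-benzylation.

**Step 2**
Reactants: 3 1-(2,5-dihydroxyphenyl)ethan-1-one
Product: 4 1-[5-(benzyloxy)-2-hydroxyphenyl]ethan-1-one
Conditions: BnBr (1.05 equiv), K2CO3, acetone, reflux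
Reagents that add atoms: benzyl bromide, BrCc1ccccc1
Why: Williamson ether synthesis, regioselective because the 2-hydroxyl is tied up in a hydrogen bond to the acetyl group, so only the 5-phenoxide is alkylated.

**Step 3**
Reactants: 2 2,4,6-tris(benzyloxy)benzaldehyde; 4 1-[5-(benzyloxy)-2-hydroxyphenyl]ethan-1-one
Product: 5 (2E)-1-[5-(benzyloxy)-2-hydroxyphenyl]-3-[2,4,6-tris(benzyloxy)phenyl]prop-2-en-1-one
Conditions: KOH (aq., 4 equiv), EtOH/THF, rt; then aq. HCl
Reagents that add atoms: none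
Why: Claisen–Schmidt (crossed aldol) condensation of the methyl ketone enolate with the non-enolisable aldehyde gives the E-enone after dehydration; the 2,6-disubstituted aryl ring keeps the 2'-hydroxychalcone from closing to a flavanone.

**Step 4**
Reactants: 5 (2E)-1-[5-(benzyloxy)-2-hydroxyphenyl]-3-[2,4,6-tris(benzyloxy)phenyl]prop-2-en-1-one
Product: 6 4-(benzyloxy)-2-{(2E)-3-[2,4,6-tris(benzyloxy)phenyl]prop-2-enoyl}phenyl trifluoromethanesulfonate
Conditions: Tf2O, pyridine, CH2Cl2, −20 → 0 °C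
Reagents that add atoms: trifluoromethanesulfonic anhydride, O=S(=O)(OS(=O)(=O)C(F)(F)F)C(F)(F)F
Why: O-sulfonylation of the phenol gives the aryl triflate, which makes this ring A carbon the site of oxidative addition in step 5.

**Step 5**
Reactants: 6 4-(benzyloxy)-2-{(2E)-3-[2,4,6-tris(benzyloxy)phenyl]prop-2-enoyl}phenyl trifluoromethanesulfonate
Product: 7 (3R)-6-(benzyloxy)-3-[2,4,6-tris(benzyloxy)phenyl]-2,3-dihydro-1H-inden-1-one
Conditions: Pd(OAc)2 (5 mol %), (R)-3,5-Xyl-MeO-BIPHEP (7.5 mol %), 1,8-bis(dimethylamino)naphthalene (2 equiv), DMF, 80 °C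
Reagents that add atoms: none
Why: Enantioselective intramolecular reductive Heck reaction (arylpalladium conjugate addition onto the enone, then hydride transfer from the tertiary amine) closes the five-membered ring; the atropisomeric bisphosphine on cationic palladium selects the enone face and so sets the benzylic stereocentre (the later C4) as R.

**Step 6**
Reactants: 7 (3R)-6-(benzyloxy)-3-[2,4,6-tris(benzyloxy)phenyl]-2,3-dihydro-1H-inden-1-one; 8 dodecanoic acid
Product: 9 (3R)-6-(benzyloxy)-3-[2,4,6-tris(benzyloxy)-3-dodecanoylphenyl]-2,3-dihydro-1H-inden-1-one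
Conditions: 8 (1.3 equiv), (CF3CO)2O (2.5 equiv), CH2Cl2, 0 °C → rt
Reagents that add atoms: none
Why: Friedel–Crafts acylation by the mixed trifluoroacetic anhydride of 8 on the only strongly activated ring (the trialkoxyphenyl ring; ring A is deactivated by the indanone carbonyl) at one of its two equivalent free positions; the first acyl group deactivates the ring against a second.

**Step 7**
Reactants: 9 (3R)-6-(benzyloxy)-3-[2,4,6-tris(benzyloxy)-3-dodecanoylphenyl]-2,3-dihydro-1H-inden-1-one; 10 4-iodophenyl trifluoromethanesulfonate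
Product: 12 4-{(3R)-6-(benzyloxy)-1-hydroxy-3-[2,4,6-tris(benzyloxy)-3-dodecanoylphenyl]-2,3-dihydro-1H-inden-1-yl}phenyl trifluoromethanesulfonate (both C1 epimers), via arylmagnesium chloride 11 (not isolated)
Conditions: 10, iPrMgCl·LiCl, THF, −40 °C; then 9, LaCl3·2LiCl, THF, −40 → 0 °C; aq. NH4Cl
Reagents that add atoms: none
Why: Iodine–magnesium exchange followed by 1,2-addition of the aryl Grignard reagent to the indanone carbonyl, which LaCl3·2LiCl activates against enolisation; the dodecanoyl ketone is shielded by two ortho-benzyloxy groups, and the configuration of the new carbinol centre is irrelevant because step 9 erases it.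

**Step 8**
Reactants: 12 4-{(3R)-6-(benzyloxy)-1-hydroxy-3-[2,4,6-tris(benzyloxy)-3-dodecanoylphenyl]-2,3-dihydro-1H-inden-1-yl}phenyl trifluoromethanesulfonate
Product: 13 4-{(3R)-6-(benzyloxy)-1-hydroperoxy-3-[2,4,6-tris(benzyloxy)-3-dodecanoylphenyl]-2,3-dihydro-1H-inden-1-yl}phenyl trifluoromethanesulfonate (both C1 epimers)
Conditions: H2O2 (50% aq., 15 equiv), H2SO4 (cat.), THF, 0 °C
Reagents that add atoms: hydrogen peroxide, OO
Why: Acid-catalysed SN1 substitution of the tertiary benzylic alcohol by hydrogen peroxide through the diarylalkyl cation gives the tertiary hydroperoxide; the C3 centre is not involved.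

**Step 9**
Reactants: 13 4-{(3R)-6-(benzyloxy)-1-hydroperoxy-3-[2,4,6-tris(benzyloxy)-3-dodecanoylphenyl]-2,3-dihydro-1H-inden-1-yl}phenyl trifluoromethanesulfonate
Product: 16 4-{(2R,4R)-7-(benzyloxy)-4-[2,4,6-tris(benzyloxy)-3-dodecanoylphenyl]-3,4-dihydro-2H-chromen-2-yl}phenyl trifluoromethanesulfonate, via oxocarbenium ion 14 (not isolated), via hemiketal 15 (not isolated)
Conditions: CF3CO2H (10 equiv), CH2Cl2, −20 → 0 °C; then Et3SiH (2.5 equiv), −40 → 0 °C
Reagents that add atoms: none
Why: Acid protonates the distal peroxide oxygen of 13 and the ring A aryl carbon (C7a of the indane) migrates from C1 to oxygen as water leaves (Hock rearrangement, the acid-induced Criegee-type 1,2-shift of benzylic hydroperoxides), so the five-membered carbocycle becomes the six-membered 2-aryl-3,4-dihydrochromenylium ion 14, which the released water holds as hemiketal 15 until triethylsilane reduces it through 14 (ionic hydrogenation of a cyclic oxocarbenium ion, as in lactol reductions). No ring is closed by cyclisation: the pyran ring arises solely by insertion of O between C7a and C1 of the indane, a ring enlargement from five to six members by a suprafacial 1,2-shift. The C4 centre is untouched and carries over from 13, while the new C2 centre is set by substrate control, hydride adding axially to C2 on the face opposite the bulky C4 aryl group so that ring B ends equatorial and cis to it; both C1 epimers of 13 converge on the same planar cation. The step needs migration of the ring A carbon in preference to ring B, which the triflate secures by making ring B the poorer migrating group (a ring B shift would only return indanone 9); it needs O–O in preference to C–O heterolysis, which the electron-poor ring B also favours by destabilising the C1 cation; and it needs reduction of the oxocarbenium ion in preference to the dodecanoyl ketone, which the two flanking benzyloxy groups and the low temperature secure.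

**Step 10**
Reactants: 16 4-{(2R,4R)-7-(benzyloxy)-4-[2,4,6-tris(benzyloxy)-3-dodecanoylphenyl]-3,4-dihydro-2H-chromen-2-yl}phenyl trifluoromethanesulfonate
Product: 18 1-{2,4,6-tris(benzyloxy)-3-[(2R,4R)-7-(benzyloxy)-2-(4-hydroxyphenyl)-3,4-dihydro-2H-chromen-4-yl]phenyl}dodecan-1-one, via aryl pinacol boronate 17 (not isolated)
Conditions: Pd(dppf)Cl2 (5 mol %), B2pin2, KOAc, 1,4-dioxane, 85 °C; then Me3NO, THF, 50 °C; aq. work-up
Reagents that add atoms: bis(pinacolato)diboron, CC1(C)OB(B2OC(C)(C)C(C)(C)O2)OC1(C)C (boron of 17 only); trimethylamine N-oxide, C[N+](C)(C)[O-]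
Why: Miyaura borylation of the aryl triflate followed by oxidation of the C–B bond with the amine N-oxide (1,2-aryl shift from boron to oxygen) unveils the ring B phenol without base, so the para-hydroxybenzylic ether at C2 is never exposed as a phenoxide that could open the ring through a quinone methide.

**Step 11**
Reactants: 18 1-{2,4,6-tris(benzyloxy)-3-[(2R,4R)-7-(benzyloxy)-2-(4-hydroxyphenyl)-3,4-dihydro-2H-chromen-4-yl]phenyl}dodecan-1-one
Product: 19 1-{2,4,6-trihydroxy-3-[(2R,4R)-7-hydroxy-2-(4-hydroxyphenyl)-3,4-dihydro-2H-chromen-4-yl]phenyl}dodecan-1-one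
Conditions: H2 (1 atm), 10% Pd/C, EtOAc/MeOH, rt
Reagents that add atoms: none
Why: Heterogeneous hydrogenolysis of the four benzyl ethers under neutral conditions at room temperature should leave the aryl ketone, the benzylic C2–O1 bond and both stereocentres untouched.

**Compound list**

1 | 2,4,6-trihydroxybenzaldehyde | O=Cc1c(O)cc(O)cc1O | starting material
2 | 2,4,6-tris(benzyloxy)benzaldehyde | O=Cc1c(OCc2ccccc2)cc(OCc2ccccc2)cc1OCc1ccccc1 | intermediate
3 | 1-(2,5-dihydroxyphenyl)ethan-1-one | CC(=O)c1cc(O)ccc1O | starting material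
4 | 1-[5-(benzyloxy)-2-hydroxyphenyl]ethan-1-one | CC(=O)c1cc(OCc2ccccc2)ccc1O | intermediate
5 | (2E)-1-[5-(benzyloxy)-2-hydroxyphenyl]-3-[2,4,6-tris(benzyloxy)phenyl]prop-2-en-1-one | O=C(/C=C/c1c(OCc2ccccc2)cc(OCc2ccccc2)cc1OCc1ccccc1)c1cc(OCc2ccccc2)ccc1O | intermediate
6 | 4-(benzyloxy)-2-{(2E)-3-[2,4,6-tris(benzyloxy)phenyl]prop-2-enoyl}phenyl trifluoromethanesulfonate | O=C(/C=C/c1c(OCc2ccccc2)cc(OCc2ccccc2)cc1OCc1ccccc1)c1cc(OCc2ccccc2)ccc1OS(=O)(=O)C(F)(F)F | intermediate
7 | (3R)-6-(benzyloxy)-3-[2,4,6-tris(benzyloxy)phenyl]-2,3-dihydro-1H-inden-1-one | C(c1ccccc1)Oc1cc(OCc2ccccc2)c([C@@H]2CC(=O)c3cc(OCc4ccccc4)ccc32)c(OCc2ccccc2)c1 | intermediate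
8 | dodecanoic acid | CCCCCCCCCCCC(=O)O | starting material
9 | (3R)-6-(benzyloxy)-3-[2,4,6-tris(benzyloxy)-3-dodecanoylphenyl]-2,3-dihydro-1H-inden-1-one | CCCCCCCCCCCC(=O)c1c(OCc2ccccc2)cc(OCc2ccccc2)c([C@@H]2CC(=O)c3cc(OCc4ccccc4)ccc32)c1OCc1ccccc1 | intermediate
10 | 4-iodophenyl trifluoromethanesulfonate | Ic1ccc(OS(=O)(=O)C(F)(F)F)cc1 | starting material
11 | {4-[(trifluoromethanesulfonyl)oxy]phenyl}magnesium chloride | Cl[Mg]c1ccc(OS(=O)(=O)C(F)(F)F)cc1 | intermediate (not isolated)
12 | 4-{(3R)-6-(benzyloxy)-1-hydroxy-3-[2,4,6-tris(benzyloxy)-3-dodecanoylphenyl]-2,3-dihydro-1H-inden-1-yl}phenyl trifluoromethanesulfonate (both C1 epimers) | CCCCCCCCCCCC(=O)c1c(OCc2ccccc2)cc(OCc2ccccc2)c([C@@H]2CC(O)(c3ccc(OS(=O)(=O)C(F)(F)F)cc3)c3cc(OCc4ccccc4)ccc32)c1OCc1ccccc1 | intermediate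
13 | 4-{(3R)-6-(benzyloxy)-1-hydroperoxy-3-[2,4,6-tris(benzyloxy)-3-dodecanoylphenyl]-2,3-dihydro-1H-inden-1-yl}phenyl trifluoromethanesulfonate (both C1 epimers) | CCCCCCCCCCCC(=O)c1c(OCc2ccccc2)cc(OCc2ccccc2)c([C@@H]2CC(OO)(c3ccc(OS(=O)(=O)C(F)(F)F)cc3)c3cc(OCc4ccccc4)ccc32)c1OCc1ccccc1 | intermediate
14 | (4R)-7-(benzyloxy)-4-[2,4,6-tris(benzyloxy)-3-dodecanoylphenyl]-2-{4-[(trifluoromethanesulfonyl)oxy]phenyl}-3,4-dihydrochromenylium trifluoroacetate | CCCCCCCCCCCC(=O)c1c(OCc2ccccc2)cc(OCc2ccccc2)c([C@@H]2CC(c3ccc(OS(=O)(=O)C(F)(F)F)cc3)=[O+]c3cc(OCc4ccccc4)ccc32)c1OCc1ccccc1.[O-]C(=O)C(F)(F)F | intermediate (not isolated)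
15 | 4-{(4R)-7-(benzyloxy)-2-hydroxy-4-[2,4,6-tris(benzyloxy)-3-dodecanoylphenyl]-3,4-dihydro-2H-chromen-2-yl}phenyl trifluoromethanesulfonate (both C2 epimers) | CCCCCCCCCCCC(=O)c1c(OCc2ccccc2)cc(OCc2ccccc2)c([C@@H]2CC(O)(c3ccc(OS(=O)(=O)C(F)(F)F)cc3)Oc3cc(OCc4ccccc4)ccc32)c1OCc1ccccc1 | intermediate (not isolated)
16 | 4-{(2R,4R)-7-(benzyloxy)-4-[2,4,6-tris(benzyloxy)-3-dodecanoylphenyl]-3,4-dihydro-2H-chromen-2-yl}phenyl trifluoromethanesulfonate | CCCCCCCCCCCC(=O)c1c(OCc2ccccc2)cc(OCc2ccccc2)c([C@@H]2C[C@H](c3ccc(OS(=O)(=O)C(F)(F)F)cc3)Oc3cc(OCc4ccccc4)ccc32)c1OCc1ccccc1 | intermediate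
17 | 1-{2,4,6-tris(benzyloxy)-3-[(2R,4R)-7-(benzyloxy)-2-[4-(4,4,5,5-tetramethyl-1,3,2-dioxaborolan-2-yl)phenyl]-3,4-dihydro-2H-chromen-4-yl]phenyl}dodecan-1-one | CCCCCCCCCCCC(=O)c1c(OCc2ccccc2)cc(OCc2ccccc2)c([C@@H]2C[C@H](c3ccc(B4OC(C)(C)C(C)(C)O4)cc3)Oc3cc(OCc4ccccc4)ccc32)c1OCc1ccccc1 | intermediate (not isolated)
18 | 1-{2,4,6-tris(benzyloxy)-3-[(2R,4R)-7-(benzyloxy)-2-(4-hydroxyphenyl)-3,4-dihydro-2H-chromen-4-yl]phenyl}dodecan-1-one | CCCCCCCCCCCC(=O)c1c(OCc2ccccc2)cc(OCc2ccccc2)c([C@@H]2C[C@H](c3ccc(O)cc3)Oc3cc(OCc4ccccc4)ccc32)c1OCc1ccccc1 | intermediate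
19 | 1-{2,4,6-trihydroxy-3-[(2R,4R)-7-hydroxy-2-(4-hydroxyphenyl)-3,4-dihydro-2H-chromen-4-yl]phenyl}dodecan-1-one | CCCCCCCCCCCC(=O)c1c(O)cc(O)c([C@@H]2C[C@H](c3ccc(O)cc3)Oc3cc(O)ccc32)c1O | target

**Step count and risks**

Total step count: 11. Longest linear sequence: 10 steps (steps 1, 3, 4, 5, 6, 7, 8, 9, 10, 11).

Steps most likely to fail:

1. Step 9. What may go wrong: in the acid the C–OOH bond ionises instead of the O–O bond (loss of hydrogen peroxide, alkene formation, unselective oxidation by the liberated peroxide), or the oxocarbenium ion is diverted before hydride arrives. Fallback (Criegee perester rearrangement with a separate reduction): it sets out from 13. Trifluoroacetic anhydride and pyridine in CH2Cl2 at −20 °C should give the tertiary peroxy trifluoroacetate F1, whose O–O bond ionises without free Brønsted acid and with the same aryl shift. This gives the ring-expanded 2-(trifluoroacetoxy)chroman ketal ester F2. F2 is then reduced in a separate operation with Et3SiH and catalytic TMSOTf in CH2Cl2 at −78 °C, and the route is rejoined at 16.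

2. Step 5. What may go wrong: slow carbopalladation at the β-carbon shielded by the 2,6-bis(benzyloxy)aryl group, leading to reduction of the triflate without cyclisation or to poor facial selectivity. Fallback (the stereocentre is set by hydride addition instead of carbon addition): it sets out from 6. A non-reductive Heck cyclisation (Pd(OAc)2, PPh3, K2CO3, DMF, 100 °C) should give the achiral 6-(benzyloxy)-3-[2,4,6-tris(benzyloxy)phenyl]-1H-inden-1-one F3. Copper hydride catalysed asymmetric conjugate reduction (Cu(OAc)2, (S)-DTBM-SEGPHOS, polymethylhydrosiloxane, t-BuOH, toluene, 0 °C; ligand antipode chosen for 3R) then returns the route at 7.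

3. Step 7. What may go wrong: deprotonation of the indanone or of the dodecanoyl ketone by the basic arylmagnesium reagent outruns 1,2-addition, or the reagent adds at the wrong carbonyl. Fallback (aryl addition before acylation, hydroperoxide made from an alkene): it sets out from 7. Reagent 11 with LaCl3·2LiCl adds to the only ketone present to give the tertiary indanol F4. Acid-catalysed dehydration (PPTS, toluene, 60 °C; no base, so the C–H at the stereocentre is not touched) gives the 3-aryl-1H-indene F5. The conditions of step 6 acylate its trialkoxyphenyl ring to give the acylated indene F6. Acid-catalysed addition of hydrogen peroxide to the double bond of F6 under the conditions of step 8 passes through the same tertiary benzylic cation and returns the route at 13.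

**Further compounds**

F1 | step 9 | 4-{(3R)-6-(benzyloxy)-3-[2,4,6-tris(benzyloxy)-3-dodecanoylphenyl]-1-[(trifluoroacetyl)peroxy]-2,3-dihydro-1H-inden-1-yl}phenyl trifluoromethanesulfonate | CCCCCCCCCCCC(=O)c1c(OCc2ccccc2)cc(OCc2ccccc2)c([C@@H]2CC(OOC(=O)C(F)(F)F)(c3ccc(OS(=O)(=O)C(F)(F)F)cc3)c3cc(OCc4ccccc4)ccc32)c1OCc1ccccc1
F2 | step 9 | (4R)-7-(benzyloxy)-4-[2,4,6-tris(benzyloxy)-3-dodecanoylphenyl]-2-{4-[(trifluoromethanesulfonyl)oxy]phenyl}-3,4-dihydro-2H-chromen-2-yl trifluoroacetate | CCCCCCCCCCCC(=O)c1c(OCc2ccccc2)cc(OCc2ccccc2)c([C@@H]2CC(OC(=O)C(F)(F)F)(c3ccc(OS(=O)(=O)C(F)(F)F)cc3)Oc3cc(OCc4ccccc4)ccc32)c1OCc1ccccc1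
F3 | step 5 | 6-(benzyloxy)-3-[2,4,6-tris(benzyloxy)phenyl]-1H-inden-1-one | C(c1ccccc1)Oc1cc(OCc2ccccc2)c(C2=CC(=O)c3cc(OCc4ccccc4)ccc32)c(OCc2ccccc2)c1
F4 | step 7 | 4-{(3R)-6-(benzyloxy)-1-hydroxy-3-[2,4,6-tris(benzyloxy)phenyl]-2,3-dihydro-1H-inden-1-yl}phenyl trifluoromethanesulfonate | C(c1ccccc1)Oc1cc(OCc2ccccc2)c([C@@H]2CC(O)(c3ccc(OS(=O)(=O)C(F)(F)F)cc3)c3cc(OCc4ccccc4)ccc32)c(OCc2ccccc2)c1
F5 | step 7 | 4-{(1R)-5-(benzyloxy)-1-[2,4,6-tris(benzyloxy)phenyl]-1H-inden-3-yl}phenyl trifluoromethanesulfonate | C(c1ccccc1)Oc1cc(OCc2ccccc2)c([C@@H]2C=C(c3ccc(OS(=O)(=O)C(F)(F)F)cc3)c3cc(OCc4ccccc4)ccc32)c(OCc2ccccc2)c1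
F6 | step 7 | 4-{(1R)-5-(benzyloxy)-1-[2,4,6-tris(benzyloxy)-3-dodecanoylphenyl]-1H-inden-3-yl}phenyl trifluoromethanesulfonate | CCCCCCCCCCCC(=O)c1c(OCc2ccccc2)cc(OCc2ccccc2)c([C@@H]2C=C(c3ccc(OS(=O)(=O)C(F)(F)F)cc3)c3cc(OCc4ccccc4)ccc32)c1OCc1ccccc1
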